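**Plan**

- Enabling feature: in ring A, C6 lies between O5 and O7 and C8 lies ortho to O7, while C4a (the other neighbour of C5) is quaternary. Both carbons can therefore receive their substituents by [3,3] shifts from ethers on O5 and O7.
- Last cuts: the two MOM ethers; then, in one operation, C6–CH2 (prenyl), C8–C4 and O7–C2 of the 2,2-dimethylpyran, back to a 5-O-(1,1-dimethylallyl) 7-O-(1,1-dimethylpropargyl) bis-ether.
- Core cuts: O1–C8a (SNAr of an aryl fluoride) and C3–C4 (enolate C-acylation) to a benzoxepinone and a 2-fluorobenzoic acid; the oxepine O–C(=CMe2) bond (copper O-vinylation); the C3–CH2 bond (enolate alkylation).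
- Forward order of rings: ring B is bought; then the oxepine; then the pyranone, which brings in ring A; last the dimethylpyran in the key step.
- Stereochemistry: the target has no stereocentre and no configured double bond (the exocyclic alkene carries two methyl groups), so nothing has to be controlled.

Key step: step 18

Assumption: 3-chloro-3-methylbut-1-yne is bought; "oxepinoflavone" below means the flavone whose C3 is joined through CH2–C(=CMe2)–O to C2' (flavone numbering, oxygens at C5, C7, C4', C5').

**Route**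

Step 1
Reactants: 1 1-(2,4,5-trihydroxyphenyl)ethan-1-one
Product: 2 1-[2-hydroxy-4,5-bis(methoxymethoxy)phenyl]ethan-1-one
Conditions: MOMCl (2.2 equiv), iPr2NEt, CH2Cl2, 0 °C to rt
Reagents that add atoms: chloromethyl methyl ether, COCCl
Why: Williamson-type O-alkylation should stop at the two free phenols, because the 2-OH is hydrogen-bonded to the acetyl carbonyl and far less nucleophilic.

Step 2
Reactants: 3 3-methylbut-2-enal
Product: 5 2-bromo-3-methylbut-2-enal, via 2,3-dibromo-3-methylbutanal 4 (not isolated)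
Conditions: Br2, CH2Cl2, −10 °C; then Et3N, 0 °C to rt
Reagents that add atoms: bromine, BrBr
Why: Bromine addition to the enal followed by amine-induced loss of HBr (the acidic α-hydrogen and the tertiary bromide) is the standard way to α-bromo enals, and the tetrasubstituted alkene has no geometry to control.

Step 3
Reactants: 5 2-bromo-3-methylbut-2-enal
Product: 6 2-bromo-3-methylbut-2-en-1-ol
Conditions: NaBH4, CeCl3·7H2O, MeOH, 0 °C
Reagents that add atoms: none
Why: Luche 1,2-reduction of the aldehyde leaves the vinylic bromide and the alkene untouched.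

Step 4
Reactants: 6 2-bromo-3-methylbut-2-en-1-ol
Product: 7 1,2-dibromo-3-methylbut-2-ene
Conditions: PBr3 (0.4 equiv), Et2O, 0 °C
Reagents that add atoms: phosphorus tribromide, BrP(Br)Br
Why: PBr3 converts a primary allylic alcohol into the bromide, and the primary allylic bromide is also the thermodynamically preferred allylic isomer.

Step 5
Reactants: 2 1-[2-hydroxy-4,5-bis(methoxymethoxy)phenyl]ethan-1-one, 7 1,2-dibromo-3-methylbut-2-ene
Product: 8 4-bromo-1-[2-hydroxy-4,5-bis(methoxymethoxy)phenyl]-5-methylhex-4-en-1-one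
Conditions: 2, LiN(iPr)2 (2.2 equiv), THF, −78 to −20 °C; then 7, −78 to 0 °C
Reagents that add atoms: none
Why: The phenoxide–enolate dianion of an o-hydroxyacetophenone is alkylated at carbon (SN2 at the allylic CH2Br, vinylic bromide inert), and low temperature with a reactive allylic bromide should limit double alkylation.

Step 6
Reactants: 8 4-bromo-1-[2-hydroxy-4,5-bis(methoxymethoxy)phenyl]-5-methylhex-4-en-1-one
Product: 9 7,8-bis(methoxymethoxy)-2-(propan-2-ylidene)-3,4-dihydro-1-benzoxepin-5(2H)-one
Conditions: CuI (10 mol %), 1,10-phenanthroline (20 mol %), Cs2CO3 (2 equiv), toluene, 100 °C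
Reagents that add atoms: none
Why: Ullmann-type intramolecular O-vinylation of the phenol by the vinyl bromide under monovalent copper catalysis closes the seven-membered ring (exo alkene) and fixes the double bond on the isopropylidene side, since the C–Br carbon becomes the C–O carbon.

Step 7
Reactants: 10 5-fluorobenzene-1,3-diol
Product: 11 1,3-bis(benzyloxy)-5-fluorobenzene
Conditions: BnBr (2.2 equiv), K2CO3, DMF, rt
Reagents that add atoms: benzyl bromide, BrCc1ccccc1
Why: Williamson etherification of both phenols gives ethers that survive enolate and carbonate chemistry and can later be removed by neutral hydrogenolysis.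

Step 8
Reactants: 11 1,3-bis(benzyloxy)-5-fluorobenzene
Product: 12 2,4-bis(benzyloxy)-6-fluorobenzaldehyde
Conditions: POCl3, DMF, 0 to 70 °C; then aq. NaOAc
Reagents that add atoms: N,N-dimethylformamide, CN(C)C=O (formyl carbon); water, O (formyl oxygen)
Why: Vilsmeier–Haack formylation should occur para to one benzyloxy group and ortho to the other (next to the small fluorine) rather than at the crowded carbon between the two benzyloxy groups.

Step 9
Reactants: 12 2,4-bis(benzyloxy)-6-fluorobenzaldehyde
Product: 13 2,4-bis(benzyloxy)-6-fluorobenzoic acid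
Conditions: NaClO2, NaH2PO4, 2-methylbut-2-ene, t-BuOH/H2O, rt
Reagents that add atoms: sodium chlorite NaClO2, [Na+].[O-]Cl=O
Why: Pinnick oxidation converts the aldehyde into the acid, with the alkene scavenging hypochlorous acid so that the electron-rich ring is not chlorinated.

Step 10
Reactants: 13 2,4-bis(benzyloxy)-6-fluorobenzoic acid, 9 7,8-bis(methoxymethoxy)-2-(propan-2-ylidene)-3,4-dihydro-1-benzoxepin-5(2H)-one
Product: 15 4-[2,4-bis(benzyloxy)-6-fluorobenzoyl]-7,8-bis(methoxymethoxy)-2-(propan-2-ylidene)-3,4-dihydro-1-benzoxepin-5(2H)-one (racemic enolisable 1,3-diketone), via 2,4-bis(benzyloxy)-6-fluorobenzoyl chloride 14 (not isolated)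
Conditions: 13, (COCl)2, cat. DMF, CH2Cl2, 0 °C to rt, evaporate; 9, LiN(SiMe3)2 (2.2 equiv), THF, −78 °C, then 14, −78 to 0 °C
Reagents that add atoms: none
Why: Claisen-type C-acylation of the lithium enolate of the benzoxepinone by the aroyl chloride is driven by deprotonation of the 1,3-diketone with the second equivalent of base, and the enol ether and MOM groups are inert to amide base.

Step 11
Reactants: 15 4-[2,4-bis(benzyloxy)-6-fluorobenzoyl]-7,8-bis(methoxymethoxy)-2-(propan-2-ylidene)-3,4-dihydro-1-benzoxepin-5(2H)-one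
Product: 16 5,7-bis(benzyloxy)-4',5'-bis(methoxymethoxy)oxepinoflavone
Conditions: K2CO3, DMF, 80 °C
Reagents that add atoms: none
Why: The enolate oxygen displaces the fluoride ortho to the aroyl carbonyl by intramolecular SNAr (addition–elimination) and closes the six-membered pyranone under purely basic conditions, which the acid-sensitive enol ether tolerates; no free phenol is present to compete.

Step 12
Reactants: 16 5,7-bis(benzyloxy)-4',5'-bis(methoxymethoxy)oxepinoflavone
Product: 17 5,7-dihydroxy-4',5'-bis(methoxymethoxy)oxepinoflavone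
Conditions: H2 (1 atm), Pd/C, EtOAc/THF, rt
Reagents that add atoms: none
Why: Hydrogenolysis of aryl benzyl ethers in neutral aprotic solvent should be much faster than reduction of the tetrasubstituted enol ether or the fully substituted chromone C2=C3 bond, and MOM ethers are inert.

Step 13
Reactants: 17 5,7-dihydroxy-4',5'-bis(methoxymethoxy)oxepinoflavone
Product: 18 5-hydroxy-7-(triisopropylsilyloxy)-4',5'-bis(methoxymethoxy)oxepinoflavone
Conditions: TIPSCl (1.1 equiv), imidazole, DMF, 0 °C
Reagents that add atoms: chlorotriisopropylsilane, CC(C)[Si](Cl)(C(C)C)C(C)C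
Why: Silylation takes the acidic, non-chelated 7-OH only, because the 5-OH is hydrogen-bonded to the C4 carbonyl and shielded by it.

Step 14
Reactants: 18 5-hydroxy-7-(triisopropylsilyloxy)-4',5'-bis(methoxymethoxy)oxepinoflavone, 19 3-chloro-3-methylbut-1-yne
Product: 20 5-(2-methylbut-3-yn-2-yloxy)-7-(triisopropylsilyloxy)-4',5'-bis(methoxymethoxy)oxepinoflavone
Conditions: 19 (3 equiv), DBU, CuCl2 (1 mol %), MeCN, 0 °C to rt
Reagents that add atoms: none
Why: In this copper-catalysed O-propargylation the copper acetylide of 19 ionises to an electrophilic allenylidene that the DBU-generated 5-phenoxide attacks at the tertiary carbon; the conditions are those known for hindered and hydrogen-bonded phenols, and the bulky silyl ether on O7 should resist the amidine.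

Step 15
Reactants: 20 5-(2-methylbut-3-yn-2-yloxy)-7-(triisopropylsilyloxy)-4',5'-bis(methoxymethoxy)oxepinoflavone
Product: 21 5-(2-methylbut-3-en-2-yloxy)-7-(triisopropylsilyloxy)-4',5'-bis(methoxymethoxy)oxepinoflavone
Conditions: H2 (1 atm), Pd/CaCO3 poisoned with Pb(OAc)2, quinoline, EtOAc, rt
Reagents that add atoms: none
Why: Lindlar semi-hydrogenation stops at the terminal alkene on the lead-poisoned palladium surface, and the tetrasubstituted enol ether, the chromone and the MOM and silyl ethers are not reduced.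

Step 16
Reactants: 21 5-(2-methylbut-3-en-2-yloxy)-7-(triisopropylsilyloxy)-4',5'-bis(methoxymethoxy)oxepinoflavone
Product: 22 7-hydroxy-5-(2-methylbut-3-en-2-yloxy)-4',5'-bis(methoxymethoxy)oxepinoflavone
Conditions: Bu4NF, AcOH, THF, 0 °C
Reagents that add atoms: none
Why: Buffered fluoride cleaves the aryl silyl ether para to the chromone carbonyl within minutes at 0 °C, and the cold, near-neutral medium protects the thermally labile tertiary allyl ether.

Step 17
Reactants: 22 7-hydroxy-5-(2-methylbut-3-en-2-yloxy)-4',5'-bis(methoxymethoxy)oxepinoflavone, 19 3-chloro-3-methylbut-1-yne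
Product: 23 5-(2-methylbut-3-en-2-yloxy)-7-(2-methylbut-3-yn-2-yloxy)-4',5'-bis(methoxymethoxy)oxepinoflavone
Conditions: 19 (2 equiv), DBU, CuCl2 (1 mol %), MeCN, 0 °C
Reagents that add atoms: none
Why: The same copper-catalysed propargylation now meets a free, non-hydrogen-bonded 7-OH and should be fast at 0 °C, far below the onset of either sigmatropic shift.

Step 18
Reactants: 23 5-(2-methylbut-3-en-2-yloxy)-7-(2-methylbut-3-yn-2-yloxy)-4',5'-bis(methoxymethoxy)oxepinoflavone
Product: 26 isocycloheterophyllin 4',5'-bis(methoxymethyl) ether, via 5-hydroxy-6-prenyl 7-O-(1,1-dimethylpropargyl) ether 24 (not isolated), via 8-allenyl-5,7-dihydroxy-6-prenyl oxepinoflavone 25 (not isolated)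
Conditions: PhNEt2 (degassed), Ar, 105 °C until 23 is consumed, then 175 °C
Reagents that add atoms: none
Why: At 105 °C the 5-O-(1,1-dimethylallyl) ether undergoes an aromatic Claisen [3,3] shift through a chair transition state; because C4a is quaternary the allyl terminus can only bond to C6, and enolisation of the dienone gives the chelated 5-OH with a normal prenyl group (24). At 175 °C the 7-O-(1,1-dimethylpropargyl) ether shifts [3,3] to C8, the only free ortho carbon (C8–C4 bond of the pyran), the allenyl dienone enolises to 25, a 1,5-hydrogen shift from O7–H to the central allene carbon gives an o-quinone methide dienone, and a thermal disrotatory oxa-6π electrocyclisation closes the 2,2-dimethylpyran by forming O7–C2. The closest known reaction types are the Claisen rearrangement of aryl 1,1-dimethylallyl ethers to ortho-prenylphenols and the thermal conversion of aryl 1,1-dimethylpropargyl ethers into 2,2-dimethyl-2H-chromenes. No stereocentre is created. The step needs site selectivity (prenyl at C6, pyran across O7 and C8), which the blocked C4a and the lower barrier of the allyl shift secure by filling C6 before the propargyl ether reacts. The amine solvent keeps the medium basic, so the tertiary ether should not ionise and the enol ether, the chromone and the MOM groups remain spectators.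

Step 19
Reactants: 26 isocycloheterophyllin 4',5'-bis(methoxymethyl) ether
Product: 27 isocycloheterophyllin
Conditions: Me3SiOTf, 2,2'-bipyridyl, MeCN, 0 °C to rt; then H2O
Reagents that add atoms: none
Why: Under these aprotic, amine-buffered conditions aryl MOM ethers are exchanged for aryl trimethylsilyl ethers that water cleaves on work-up, so no free Brønsted acid meets the aryl enol ether, the chromene or the prenyl phenol.

**Compound list**

1 | 1-(2,4,5-trihydroxyphenyl)ethan-1-one | CC(=O)c1cc(O)c(O)cc1O | starting material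
2 | 1-[2-hydroxy-4,5-bis(methoxymethoxy)phenyl]ethan-1-one | CC(=O)c1cc(OCOC)c(OCOC)cc1O | intermediate
3 | 3-methylbut-2-enal | CC(C)=CC=O | starting material
4 | 2,3-dibromo-3-methylbutanal (racemic, not isolated) | CC(C)(Br)C(Br)C=O | intermediate
5 | 2-bromo-3-methylbut-2-enal | CC(C)=C(Br)C=O | intermediate
6 | 2-bromo-3-methylbut-2-en-1-ol | CC(C)=C(Br)CO | intermediate
7 | 1,2-dibromo-3-methylbut-2-ene | CC(C)=C(Br)CBr | intermediate
8 | 4-bromo-1-[2-hydroxy-4,5-bis(methoxymethoxy)phenyl]-5-methylhex-4-en-1-one | CC(C)=C(Br)CCC(=O)c1cc(OCOC)c(OCOC)cc1O | intermediate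
9 | 7,8-bis(methoxymethoxy)-2-(propan-2-ylidene)-3,4-dihydro-1-benzoxepin-5(2H)-one | CC(C)=C1CCC(=O)c2cc(OCOC)c(OCOC)cc2O1 | intermediate
10 | 5-fluorobenzene-1,3-diol | Oc1cc(O)cc(F)c1 | starting material
11 | 1,3-bis(benzyloxy)-5-fluorobenzene | Fc1cc(OCc2ccccc2)cc(OCc2ccccc2)c1 | intermediate
12 | 2,4-bis(benzyloxy)-6-fluorobenzaldehyde | O=Cc1c(F)cc(OCc2ccccc2)cc1OCc1ccccc1 | intermediate
13 | 2,4-bis(benzyloxy)-6-fluorobenzoic acid | OC(=O)c1c(F)cc(OCc2ccccc2)cc1OCc1ccccc1 | intermediate
14 | 2,4-bis(benzyloxy)-6-fluorobenzoyl chloride (not isolated) | O=C(Cl)c1c(F)cc(OCc2ccccc2)cc1OCc1ccccc1 | intermediate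
15 | 4-[2,4-bis(benzyloxy)-6-fluorobenzoyl]-7,8-bis(methoxymethoxy)-2-(propan-2-ylidene)-3,4-dihydro-1-benzoxepin-5(2H)-one (racemic, enolisable) | CC(C)=C1CC(C(=O)c2c(F)cc(OCc3ccccc3)cc2OCc2ccccc2)C(=O)c2cc(OCOC)c(OCOC)cc2O1 | intermediate
16 | 5,7-bis(benzyloxy)-4',5'-bis(methoxymethoxy)oxepinoflavone | C(Oc1cc(OCc2ccccc2)cc2oc3c(c(=O)c12)CC(=C(C)C)Oc1cc(OCOC)c(OCOC)cc1-3)c1ccccc1 | intermediate
17 | 5,7-dihydroxy-4',5'-bis(methoxymethoxy)oxepinoflavone | Oc1cc(O)cc2oc3c(c(=O)c12)CC(=C(C)C)Oc1cc(OCOC)c(OCOC)cc1-3 | intermediate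
18 | 5-hydroxy-7-(triisopropylsilyloxy)-4',5'-bis(methoxymethoxy)oxepinoflavone | Oc1cc(O[Si](C(C)C)(C(C)C)C(C)C)cc2oc3c(c(=O)c12)CC(=C(C)C)Oc1cc(OCOC)c(OCOC)cc1-3 | intermediate
19 | 3-chloro-3-methylbut-1-yne | CC(C)(Cl)C#C | starting material
20 | 5-(2-methylbut-3-yn-2-yloxy)-7-(triisopropylsilyloxy)-4',5'-bis(methoxymethoxy)oxepinoflavone | C#CC(C)(C)Oc1cc(O[Si](C(C)C)(C(C)C)C(C)C)cc2oc3c(c(=O)c12)CC(=C(C)C)Oc1cc(OCOC)c(OCOC)cc1-3 | intermediate
21 | 5-(2-methylbut-3-en-2-yloxy)-7-(triisopropylsilyloxy)-4',5'-bis(methoxymethoxy)oxepinoflavone | C=CC(C)(C)Oc1cc(O[Si](C(C)C)(C(C)C)C(C)C)cc2oc3c(c(=O)c12)CC(=C(C)C)Oc1cc(OCOC)c(OCOC)cc1-3 | intermediate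
22 | 7-hydroxy-5-(2-methylbut-3-en-2-yloxy)-4',5'-bis(methoxymethoxy)oxepinoflavone | C=CC(C)(C)Oc1cc(O)cc2oc3c(c(=O)c12)CC(=C(C)C)Oc1cc(OCOC)c(OCOC)cc1-3 | intermediate
23 | 5-(2-methylbut-3-en-2-yloxy)-7-(2-methylbut-3-yn-2-yloxy)-4',5'-bis(methoxymethoxy)oxepinoflavone (key-step precursor) | C=CC(C)(C)Oc1cc(OC(C)(C)C#C)cc2oc3c(c(=O)c12)CC(=C(C)C)Oc1cc(OCOC)c(OCOC)cc1-3 | intermediate
24 | 5-hydroxy-6-(3-methylbut-2-en-1-yl)-7-(2-methylbut-3-yn-2-yloxy)-4',5'-bis(methoxymethoxy)oxepinoflavone (not isolated) | Oc1c(CC=C(C)C)c(OC(C)(C)C#C)cc2oc3c(c(=O)c12)CC(=C(C)C)Oc1cc(OCOC)c(OCOC)cc1-3 | intermediate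
25 | 5,7-dihydroxy-6-(3-methylbut-2-en-1-yl)-8-(3-methylbuta-1,2-dien-1-yl)-4',5'-bis(methoxymethoxy)oxepinoflavone (not isolated) | Oc1c(CC=C(C)C)c(O)c(C=C=C(C)C)c2oc3c(c(=O)c12)CC(=C(C)C)Oc1cc(OCOC)c(OCOC)cc1-3 | intermediate
26 | isocycloheterophyllin 4',5'-bis(methoxymethyl) ether (key-step product) | CC(C)=CCc1c2c(c3oc4c(c(=O)c3c1O)CC(=C(C)C)Oc1cc(OCOC)c(OCOC)cc1-4)C=CC(C)(C)O2 | intermediate
27 | isocycloheterophyllin | CC(C)=CCc1c2c(c3oc4c(c(=O)c3c1O)CC(=C(C)C)Oc1cc(O)c(O)cc1-4)C=CC(C)(C)O2 | target

**Step count and risks**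

Total: 19 steps. Longest linear sequence: 15 steps (3 to 27 through steps 2–6 and 10–19).

Steps most likely to fail:

1. Step 6 (oxepine closure). The seven-membered ring closure on the flexible keto-phenol may be slower than O-vinylation through the ketone enolate (five-membered closure leading to a furan), reductive loss of bromide or oligomerisation. The fallback sets out from 2 (with 7 and with 14 made from 13) and comes back at 16; it inverts the order of ring formation so that the oxepine closes last on a rigid flavone. Compound 2 is deprotonated with LiN(SiMe3)2 (3 equiv, THF, −78 °C) and C-acylated with 14 to give 1-[2,4-bis(benzyloxy)-6-fluorophenyl]-3-[2-hydroxy-4,5-bis(methoxymethoxy)phenyl]propane-1,3-dione F1. C-alkylation of this diketone with 7 (K2CO3, acetone) should give 1-[2,4-bis(benzyloxy)-6-fluorophenyl]-2-(2-bromo-3-methylbut-2-en-1-yl)-3-[2-hydroxy-4,5-bis(methoxymethoxy)phenyl]propane-1,3-dione F2. K2CO3 in DMF at 80 °C closes the pyranone by SNAr to 5,7-bis(benzyloxy)-3-(2-bromo-3-methylbut-2-en-1-yl)-2-[2-hydroxy-4,5-bis(methoxymethoxy)phenyl]chromen-4-one F3, in which C2=C3 holds phenol and vinyl bromide cis and no enolisable ketone is left. Palladium-catalysed C–O coupling (Pd2(dba)3, tBuXPhos, K3PO4, toluene, 90 °C; zerovalent palladium inserts into the vinyl C–Br bond) then closes the oxepine to 16.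

2. Step 14 (5-O-propargylation). O-alkylation of the hydrogen-bonded, peri-hindered 5-hydroxyl may stall, and slow loss of the 7-O-silyl group under the amidine base would divert the electrophile to O7. The fallback sets out from 18 and comes back at 21, bypassing 20 and step 15. The tertiary allyl ether is installed directly by decarboxylative O-allylation with tert-butyl 2-methylbut-3-en-2-yl carbonate and Pd(PPh3)4 (zerovalent palladium, THF, 0 °C); the phenoxide formed by the released tert-butoxide attacks the more substituted terminus of the 1,1-dimethylallyl palladium cation under kinetic control. No amidine base and no alkyne reduction are needed, and no new compound arises.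

3. Step 18 (cascade). The order of events may be lost: propargyl migration to C6 before the allyl shift is complete would give the linear pyran, and the tertiary allyl ether may ionise and eliminate to isoprene and the 5-phenol. The fallback sets out from 22 and comes back at 26; the two shifts are run separately. Compound 22 is heated alone (PhNEt2, 105 °C), so that only the allyl Claisen can occur, giving 5,7-dihydroxy-6-(3-methylbut-2-en-1-yl)-4',5'-bis(methoxymethoxy)oxepinoflavone F4. The free, non-chelated 7-OH is then propargylated selectively with 19 (DBU, CuCl2, MeCN, 0 °C) to give 24, now isolated. Heating 24 (PhNEt2, 175 °C) with C6 already blocked should give 26.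

**Further compounds**

F1 | step 6 | 1-[2,4-bis(benzyloxy)-6-fluorophenyl]-3-[2-hydroxy-4,5-bis(methoxymethoxy)phenyl]propane-1,3-dione | O=C(CC(=O)c1cc(OCOC)c(OCOC)cc1O)c1c(F)cc(OCc2ccccc2)cc1OCc1ccccc1
F2 | step 6 | 1-[2,4-bis(benzyloxy)-6-fluorophenyl]-2-(2-bromo-3-methylbut-2-en-1-yl)-3-[2-hydroxy-4,5-bis(methoxymethoxy)phenyl]propane-1,3-dione | O=C(C(CC(Br)=C(C)C)C(=O)c1cc(OCOC)c(OCOC)cc1O)c1c(F)cc(OCc2ccccc2)cc1OCc1ccccc1
F3 | step 6 | 5,7-bis(benzyloxy)-3-(2-bromo-3-methylbut-2-en-1-yl)-2-[2-hydroxy-4,5-bis(methoxymethoxy)phenyl]chromen-4-one | CC(C)=C(Br)Cc1c(-c2cc(OCOC)c(OCOC)cc2O)oc2cc(OCc3ccccc3)cc(OCc3ccccc3)c2c1=O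
F0 | step 14 | none | none
F4 | step 18 | 5,7-dihydroxy-6-(3-methylbut-2-en-1-yl)-4',5'-bis(methoxymethoxy)oxepinoflavone | Oc1c(CC=C(C)C)c(O)cc2oc3c(c(=O)c12)CC(=C(C)C)Oc1cc(OCOC)c(OCOC)cc1-3
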